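## Retrosynthetic overview

1. Ring labels: A = trioxygenated ring (C1 carries the carbinol carbon; C3–OH, C4–OH, C5–O–aryl), B = para-linked phenoxy ring, C = 3-hydroxy-1,2-disubstituted ring, D = meta-linked ring. The 18-membered macrocycle is the only ring formed and is closed last.
2. Key disconnection: the ether bond between the ring B oxygen and C5 of ring A, made by oxidative polarity reversal of ring A. The enabling feature is the 2-alkoxyphenol array of ring A (free C3–OH beside the C4 oxygen, which is beside C5). PhI(OAc)2 turns it into an orthoquinol acetate in which C5 is the δ-carbon of a dienone and C4 bears a leaving group, so the ring B phenoxide can add at C5 and ring A rearomatizes.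
3. Acyclic precursor: an (S)-carbinol from asymmetric transfer hydrogenation of a deoxybenzoin, which comes from Sonogashira coupling of a ring A alkyne with the ring D iodide and regioselective alkyne hydration.
4. B–C–D fragment: SNAr of 3-iodophenol on a 2-fluorobenzaldehyde (ring C–O–ring D ether), Wittig olefination with a ring B phosphonium salt, diimide reduction, silylation.
5. End game: hydrogenolysis of the two benzyl ethers.

Key step: step 11

Remark: 2-fluoro-3-hydroxybenzaldehyde, 3-iodophenol, 4-hydroxybenzyl alcohol and 4-(benzyloxy)-3-hydroxybenzaldehyde are taken as commercial, and the 18-membered ring is taken as conformationally mobile, so the carbinol carbon is the only stereogenic element.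

## Route

Step 1
Reactants: 1 2-fluoro-3-hydroxybenzaldehyde
Product: 2 3-(benzyloxy)-2-fluorobenzaldehyde
Conditions: BnBr, K2CO3, DMF, rt
Reagents that add atoms: benzyl bromide, BrCc1ccccc1
Why: Williamson O-benzylation of the phenol; the aldehyde and the aryl fluoride are inert to carbonate at room temperature.

Step 2
Reactants: 2 3-(benzyloxy)-2-fluorobenzaldehyde; 3 3-iodophenol
Product: 4 3-(benzyloxy)-2-(3-iodophenoxy)benzaldehyde
Conditions: K2CO3, DMA, 120 °C
Reagents that add atoms: none
Why: Nucleophilic aromatic substitution (SNAr) in which the ortho-formyl group activates the fluoride towards the phenoxide of 3, while the aryl iodide is inert in the absence of a transition metal.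

Step 3
Reactants: 5 4-hydroxybenzyl alcohol
Product: 6 (4-hydroxybenzyl)triphenylphosphonium bromide
Conditions: PPh3·HBr, MeCN, reflux
Reagents that add atoms: triphenylphosphine hydrobromide, [Br-].c1ccc(cc1)[PH+](c1ccccc1)c1ccccc1
Why: Acid-promoted phosphonium salt formation from a para-hydroxybenzylic alcohol, whose ionization is assisted by the para-hydroxyl, should give the salt directly without phenol protection.

Step 4
Reactants: 4 3-(benzyloxy)-2-(3-iodophenoxy)benzaldehyde; 6 (4-hydroxybenzyl)triphenylphosphonium bromide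
Product: 7 4-{2-[3-(benzyloxy)-2-(3-iodophenoxy)phenyl]ethenyl}phenol (E/Z mixture)
Conditions: KOtBu (2.1 equiv relative to 6), THF, 0 °C; then 4, 0 °C to rt; aq NH4Cl
Reagents that add atoms: none
Why: Wittig olefination of the aryl aldehyde with the benzylic phosphonium salt, run with two equivalents of base because of the free phenol; the E/Z mixture is acceptable because the double bond is saturated in step 5.

Step 5
Reactants: 7 4-{2-[3-(benzyloxy)-2-(3-iodophenoxy)phenyl]ethenyl}phenol
Product: 8 4-{2-[3-(benzyloxy)-2-(3-iodophenoxy)phenyl]ethyl}phenol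
Conditions: TsNHNH2 (excess), NaOAc, DME/H2O, reflux
Reagents that add atoms: none
Why: Diimide, generated in the flask from TsNHNH2, transfers H2 to the stilbene in a concerted syn fashion and, unlike hydrogenation over palladium, should leave the aryl iodide and the benzyl ether intact.

Step 6
Reactants: 8 4-{2-[3-(benzyloxy)-2-(3-iodophenoxy)phenyl]ethyl}phenol
Product: 9 {4-[2-(3-(benzyloxy)-2-(3-iodophenoxy)phenyl)ethyl]phenoxy}tri(propan-2-yl)silane
Conditions: TIPSCl, imidazole, DMF, rt
Reagents that add atoms: chlorotri(propan-2-yl)silane (TIPSCl), CC(C)[Si](Cl)(C(C)C)C(C)C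
Why: Silylation of the only free phenol; the TIPS ether should survive amine bases, aqueous gold catalysis and formic acid, and is cleaved by fluoride exactly when the ring B phenoxide is needed in step 11.

Step 7
Reactants: 10 4-(benzyloxy)-3-hydroxybenzaldehyde
Product: 11 2-(benzyloxy)-5-ethynylphenol
Conditions: dimethyl (1-diazo-2-oxopropyl)phosphonate, K2CO3 (2.5 equiv), MeOH, 0 °C to rt
Reagents that add atoms: dimethyl (1-diazo-2-oxopropyl)phosphonate, CC(=O)C(=[N+]=[N-])P(=O)(OC)OC
Why: Ohira–Bestmann (Seyferth–Gilbert) homologation of the aldehyde to the terminal alkyne under K2CO3/MeOH, which tolerates the free phenol when extra base is used.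

Step 8
Reactants: 9 {4-[2-(3-(benzyloxy)-2-(3-iodophenoxy)phenyl)ethyl]phenoxy}tri(propan-2-yl)silane; 11 2-(benzyloxy)-5-ethynylphenol
Product: 12 2-(benzyloxy)-5-({3-[2-(benzyloxy)-6-(2-{4-[(triisopropylsilyl)oxy]phenyl}ethyl)phenoxy]phenyl}ethynyl)phenol
Conditions: PdCl2(PPh3)2 (3 mol %), CuI (5 mol %), Et3N, THF, rt, degassed
Reagents that add atoms: none
Why: Sonogashira coupling of the aryl iodide at room temperature tolerates the free phenol, the silyl ether and the benzyl ethers, and the hydroxyl is meta to the alkyne so no benzofuran can form.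

Step 9
Reactants: 12 2-(benzyloxy)-5-({3-[2-(benzyloxy)-6-(2-{4-[(triisopropylsilyl)oxy]phenyl}ethyl)phenoxy]phenyl}ethynyl)phenol
Product: 13 1-[4-(benzyloxy)-3-hydroxyphenyl]-2-{3-[2-(benzyloxy)-6-(2-{4-[(triisopropylsilyl)oxy]phenyl}ethyl)phenoxy]phenyl}ethan-1-one
Conditions: [AuCl(IPr)] (3 mol %), AgSbF6 (3 mol %), 1,4-dioxane/H2O (4:1), 80 °C
Reagents that add atoms: water, O
Why: Gold-catalysed alkyne hydration in which water should attack the alkyne carbon attached to ring A, because the para-benzyloxy group stabilizes positive charge there and the meta-aryloxy group of ring D destabilizes it at the other carbon, so the carbonyl ends up next to ring A.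

Step 10
Reactants: 13 1-[4-(benzyloxy)-3-hydroxyphenyl]-2-{3-[2-(benzyloxy)-6-(2-{4-[(triisopropylsilyl)oxy]phenyl}ethyl)phenoxy]phenyl}ethan-1-one
Product: 14 2-(benzyloxy)-5-[(1S)-1-hydroxy-2-{3-[2-(benzyloxy)-6-(2-{4-[(triisopropylsilyl)oxy]phenyl}ethyl)phenoxy]phenyl}ethyl]phenol
Conditions: RuCl[(S,S)-TsDPEN](p-cymene) (2 mol %), HCO2H/Et3N (5:2), EtOAc, 40 °C
Reagents that add atoms: none
Why: Noyori asymmetric transfer hydrogenation, in which the (S,S)-TsDPEN ligand should deliver hydride to the ketone face that gives the (S)-carbinol, the conjugated ring A acting as the CH/π-directing large group and CH2Ar as the small one, as for deoxybenzoin.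

Step 11
Reactants: 14 2-(benzyloxy)-5-[(1S)-1-hydroxy-2-{3-[2-(benzyloxy)-6-(2-{4-[(triisopropylsilyl)oxy]phenyl}ethyl)phenoxy]phenyl}ethyl]phenol
Product: 18 dibenzyl-protected macrocyclic (S)-carbinol (ring A: C3–OH free; C4–OBn; C5–O–ring B; ring C: OBn), via orthoquinol acetate 15 (not isolated), via ring B phenoxide 16 (not isolated), via macrocyclic 1,6-adduct 17 (not isolated)
Conditions: PhI(OAc)2 (1.05 equiv), CH2Cl2, −78 to −30 °C; then the cold solution added over 8 h to Bu4NF (3 equiv), THF, 0 °C (final 1 mM); aq NH4Cl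
Reagents that add atoms: none
Why: Proposed new method: PhI(OAc)2 (trivalent iodine) dearomatizes the 2-benzyloxyphenol of ring A by Wessely-type ortho-acetoxylation at C4 to the orthoquinol acetate 15, a linear 2,4-dienone (C3=O, C1=C2, C5=C6) whose δ-carbon is C5 and whose neighbouring acetal carbon C4 carries acetate; fluoride then removes the TIPS group to give phenoxide 16, which adds through oxygen to C5 (oxa-1,6-addition) to give 17, and loss of acetic acid across C4–C5 rearomatizes ring A to 18. The closest known reaction type is the oxidative nucleophilic substitution of 2-alkoxyphenols through orthoquinol acetates or ortho-quinone monoketals, in which tethered nitrogen or carbon nucleophiles add to the dienone and the ring rearomatizes by loss of an acetal substituent; new here are the phenoxide nucleophile and the macrocyclic ring size. The 18-membered ring closes by an 18-endo-trig conjugate addition (the attacked C5=C6 bond lies inside the new ring), and the net result joins two nucleophilic atoms, a phenol oxygen and an arene CH carbon, by polarity reversal of ring A. No new stereocentre remains, since the sp3 centres at C4 and C5 of 15 to 17 are lost on rearomatization, and the (S)-carbinol is not acidic, not para to a free phenoxide and not oxidized by PhI(OAc)2. The step needs C5 over C1, C2 and C6 as the site of attack, O- over C-attack of the phenoxide and ring closure over oligomerization: the β-carbon C1 is substituted and its adduct can only revert, C2 and C6 are not acceptor positions once the C4 carbonyl of the formal ortho-quinone is masked as the acetal (direct allylic displacement of acetate at C6 is the pathway to watch), a tetrabutylammonium phenoxide in THF should react at oxygen, and slow addition keeps the reactive species near 1 mM. The TIPS ether keeps ring B inert to PhI(OAc)2 until the oxidation of ring A is complete.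

Step 12
Reactants: 18 dibenzyl-protected macrocyclic (S)-carbinol
Product: 19 target macrocycle CNP0333307.1, (S)-configured
Conditions: H2 (1 atm), 10% Pd/C, EtOAc/MeOH (4:1), rt; work-up under argon
Reagents that add atoms: none
Why: Hydrogenolysis of the two aryl benzyl ethers over Pd/C under neutral conditions, where para-hydroxybenzylic secondary alcohols normally survive, should release the triphenol without touching the stereocentre or the diaryl ethers.

## Compound list

1 | 2-fluoro-3-hydroxybenzaldehyde | O=Cc1cccc(O)c1F | starting material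
2 | 3-(benzyloxy)-2-fluorobenzaldehyde | O=Cc1cccc(OCc2ccccc2)c1F | intermediate
3 | 3-iodophenol | Oc1cccc(I)c1 | starting material
4 | 3-(benzyloxy)-2-(3-iodophenoxy)benzaldehyde | O=Cc1cccc(OCc2ccccc2)c1Oc1cccc(I)c1 | intermediate
5 | 4-hydroxybenzyl alcohol | OCc1ccc(O)cc1 | starting material
6 | (4-hydroxybenzyl)triphenylphosphonium bromide | Oc1ccc(C[P+](c2ccccc2)(c2ccccc2)c2ccccc2)cc1.[Br-] | intermediate
7 | 4-{2-[3-(benzyloxy)-2-(3-iodophenoxy)phenyl]ethenyl}phenol (E/Z mixture) | Oc1ccc(C=Cc2cccc(OCc3ccccc3)c2Oc2cccc(I)c2)cc1 | intermediate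
8 | 4-{2-[3-(benzyloxy)-2-(3-iodophenoxy)phenyl]ethyl}phenol | Oc1ccc(CCc2cccc(OCc3ccccc3)c2Oc2cccc(I)c2)cc1 | intermediate
9 | {4-[2-(3-(benzyloxy)-2-(3-iodophenoxy)phenyl)ethyl]phenoxy}tri(propan-2-yl)silane | CC(C)[Si](Oc1ccc(CCc2cccc(OCc3ccccc3)c2Oc2cccc(I)c2)cc1)(C(C)C)C(C)C | intermediate
10 | 4-(benzyloxy)-3-hydroxybenzaldehyde | O=Cc1ccc(OCc2ccccc2)c(O)c1 | starting material
11 | 2-(benzyloxy)-5-ethynylphenol | C#Cc1ccc(OCc2ccccc2)c(O)c1 | intermediate
12 | 2-(benzyloxy)-5-({3-[2-(benzyloxy)-6-(2-{4-[(triisopropylsilyl)oxy]phenyl}ethyl)phenoxy]phenyl}ethynyl)phenol | CC(C)[Si](Oc1ccc(CCc2cccc(OCc3ccccc3)c2Oc2cccc(C#Cc3ccc(OCc4ccccc4)c(O)c3)c2)cc1)(C(C)C)C(C)C | intermediate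
13 | 1-[4-(benzyloxy)-3-hydroxyphenyl]-2-{3-[2-(benzyloxy)-6-(2-{4-[(triisopropylsilyl)oxy]phenyl}ethyl)phenoxy]phenyl}ethan-1-one | CC(C)[Si](Oc1ccc(CCc2cccc(OCc3ccccc3)c2Oc2cccc(CC(=O)c3ccc(OCc4ccccc4)c(O)c3)c2)cc1)(C(C)C)C(C)C | intermediate
14 | 2-(benzyloxy)-5-[(1S)-1-hydroxy-2-{3-[2-(benzyloxy)-6-(2-{4-[(triisopropylsilyl)oxy]phenyl}ethyl)phenoxy]phenyl}ethyl]phenol | CC(C)[Si](Oc1ccc(CCc2cccc(OCc3ccccc3)c2Oc2cccc(C[C@H](O)c3ccc(OCc4ccccc4)c(O)c3)c2)cc1)(C(C)C)C(C)C | intermediate
15 | orthoquinol acetate of 14: ring A as 6-acetoxy-6-(benzyloxy)cyclohexa-2,4-dien-1-one carrying the (1S)-1-hydroxy-2-arylethyl chain at its C3 (both epimers at the acetal carbon), TIPS ether intact | CC(C)[Si](Oc1ccc(CCc2cccc(OCc3ccccc3)c2Oc2cccc(C[C@H](O)C3=CC(=O)C(OCc4ccccc4)(OC(C)=O)C=C3)c2)cc1)(C(C)C)C(C)C | intermediate (not isolated)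
16 | tetrabutylammonium ring B phenoxide of desilylated 15 | [O-]c1ccc(CCc2cccc(OCc3ccccc3)c2Oc2cccc(C[C@H](O)C3=CC(=O)C(OCc4ccccc4)(OC(C)=O)C=C3)c2)cc1.CCCC[N+](CCCC)(CCCC)CCCC | intermediate (not isolated)
17 | macrocyclic 1,6-adduct, drawn as the dienol: ring A C5 sp3 (H, O–ring B), C4 sp3 (OBn, OAc), configuration at C4 and C5 undefined | OC1=CC2=CC(C1(OCc1ccccc1)OC(C)=O)Oc1ccc(cc1)CCc1cccc(OCc3ccccc3)c1Oc1cccc(c1)C[C@@H]2O | intermediate (not isolated)
18 | dibenzyl-protected macrocyclic (S)-carbinol (ring A: 3-OH, 4-OBn, 5-O–ring B; ring C: OBn) | Oc1cc2cc(c1OCc1ccccc1)Oc1ccc(cc1)CCc1cccc(OCc3ccccc3)c1Oc1cccc(c1)C[C@@H]2O | intermediate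
19 | target macrocycle CNP0333307.1, (S)-carbinol | Oc1cc2cc(c1O)Oc1ccc(cc1)CCc1cccc(O)c1Oc1cccc(c1)C[C@@H]2O | target

## Step count and risks

Total: 12 steps. Longest linear sequence: 10 steps (steps 1, 2, 4, 5, 6, 8, 9, 10, 11, 12).

**Step 11 (proposed new method).** What may go wrong: attack of the phenoxide at the wrong ring A carbon (allylic displacement of acetate at C6), acyl transfer from the orthoquinol acetate to the phenoxide or to fluoride before ring closure, Diels–Alder dimerization of the dienone, or oligomerization. The fallback uses only known chemistry and closes the same O–C5 bond by a copper-catalysed Ullmann diaryl ether macrocyclization; it sets out from 9 and comes back to the route at 19. Commercial 3-bromo-4,5-dihydroxybenzaldehyde is dibenzylated (BnBr, K2CO3, DMF) to 3,4-bis(benzyloxy)-5-bromobenzaldehyde F1 and homologated (dimethyl (1-diazo-2-oxopropyl)phosphonate, K2CO3, MeOH) to 1,2-bis(benzyloxy)-3-bromo-5-ethynylbenzene F2. Sonogashira coupling of F2 with 9 at room temperature (PdCl2(PPh3)2, CuI, Et3N), where the aryl iodide of 9 reacts and the hindered aryl bromide should not, gives the bromo diarylalkyne F3. Hydration as in step 9 gives the bromo ketone F4, and transfer hydrogenation as in step 10 gives the bromo (S)-carbinol F5. Bu4NF in THF removes the silyl group to give the bromo phenol F6. Intramolecular Ullmann etherification (CuI, N,N-dimethylglycine, Cs2CO3, dioxane, 95 °C, 2 mM) gives the tribenzyl macrocycle F7, and hydrogenolysis (H2, Pd/C) of its three benzyl ethers gives 19.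

**Step 9.** What may go wrong: poor regioselectivity of water addition across the diarylalkyne, or loss of the silyl ether under Lewis-acidic aqueous conditions. The fallback builds the deoxybenzoin by palladium-catalysed ketone α-arylation instead; it sets out from 9 and comes back at 13. Commercial 3',4'-dihydroxyacetophenone is benzylated selectively at the more acidic para-hydroxyl (BnBr, 1 equiv K2CO3, DMF) to 1-[4-(benzyloxy)-3-hydroxyphenyl]ethanone F8 and protected (MOMCl, iPr2NEt) as 1-[4-(benzyloxy)-3-(methoxymethoxy)phenyl]ethanone F9. α-Arylation of F9 with 9 (Pd2(dba)3, XPhos, K3PO4, toluene, 80 °C) gives the MOM-protected deoxybenzoin F10. Mild acid (cat. HCl, MeOH/THF, 40 °C) removes the MOM group at the ketone stage, before the acid-sensitive carbinol exists, and gives 13.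

**Step 12.** What may go wrong: over-reduction by hydrogenolysis of the electron-rich benzylic C–O bond, incomplete debenzylation, or aerial oxidation of the pyrogallol-type ring on work-up. The fallback masks the carbinol before hydrogenolysis; it sets out from 18 and comes back at 19. Silylation of the ring A phenol and the carbinol (TBSOTf, 2,6-lutidine, CH2Cl2, 0 °C) gives the bis(silyl ether) F11, in which the bulky benzylic silyl ether should resist C–O hydrogenolysis. Hydrogenolysis (H2, Pd/C, EtOAc) gives the debenzylated bis(silyl ether) F12, and buffered fluoride (Bu4NF/AcOH, THF, 0 °C) gives 19.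

## Further compounds

F1 | step 11 | 3,4-bis(benzyloxy)-5-bromobenzaldehyde | O=Cc1cc(Br)c(OCc2ccccc2)c(OCc2ccccc2)c1
F2 | step 11 | 1,2-bis(benzyloxy)-3-bromo-5-ethynylbenzene | C#Cc1cc(Br)c(OCc2ccccc2)c(OCc2ccccc2)c1
F3 | step 11 | bromo diarylalkyne (ring A: 3,4-bis(benzyloxy)-5-bromo; TIPS ether on ring B) | CC(C)[Si](Oc1ccc(CCc2cccc(OCc3ccccc3)c2Oc2cccc(C#Cc3cc(Br)c(OCc4ccccc4)c(OCc4ccccc4)c3)c2)cc1)(C(C)C)C(C)C
F4 | step 11 | bromo ketone: 1-[3,4-bis(benzyloxy)-5-bromophenyl]-2-arylethan-1-one | CC(C)[Si](Oc1ccc(CCc2cccc(OCc3ccccc3)c2Oc2cccc(CC(=O)c3cc(Br)c(OCc4ccccc4)c(OCc4ccccc4)c3)c2)cc1)(C(C)C)C(C)C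
F5 | step 11 | bromo (S)-carbinol: (1S)-1-[3,4-bis(benzyloxy)-5-bromophenyl]-2-arylethan-1-ol, TIPS ether | CC(C)[Si](Oc1ccc(CCc2cccc(OCc3ccccc3)c2Oc2cccc(C[C@H](O)c3cc(Br)c(OCc4ccccc4)c(OCc4ccccc4)c3)c2)cc1)(C(C)C)C(C)C
F6 | step 11 | bromo phenol: desilylated F5 | Oc1ccc(CCc2cccc(OCc3ccccc3)c2Oc2cccc(C[C@H](O)c3cc(Br)c(OCc4ccccc4)c(OCc4ccccc4)c3)c2)cc1
F7 | step 11 | tribenzyl macrocycle (ring A: 3,4-bis(benzyloxy); ring C: OBn; (S)-carbinol) | C(Oc1cc2cc(c1OCc1ccccc1)Oc1ccc(cc1)CCc1cccc(OCc3ccccc3)c1Oc1cccc(c1)C[C@@H]2O)c1ccccc1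
F8 | step 9 | 1-[4-(benzyloxy)-3-hydroxyphenyl]ethanone | CC(=O)c1ccc(OCc2ccccc2)c(O)c1
F9 | step 9 | 1-[4-(benzyloxy)-3-(methoxymethoxy)phenyl]ethanone | COCOc1cc(C(C)=O)ccc1OCc1ccccc1
F10 | step 9 | MOM-protected deoxybenzoin (3-O-methoxymethyl ether of 13) | CC(C)[Si](Oc1ccc(CCc2cccc(OCc3ccccc3)c2Oc2cccc(CC(=O)c3ccc(OCc4ccccc4)c(OCOC)c3)c2)cc1)(C(C)C)C(C)C
F11 | step 12 | bis(tert-butyldimethylsilyl) ether of 18 (ring A C3–O and carbinol O silylated) | CC(C)(C)[Si](C)(C)Oc1cc2cc(c1OCc1ccccc1)Oc1ccc(cc1)CCc1cccc(OCc3ccccc3)c1Oc1cccc(c1)C[C@@H]2O[Si](C)(C)C(C)(C)C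
F12 | step 12 | debenzylated bis(silyl ether) (ring A C4–OH and ring C–OH free) | CC(C)(C)[Si](C)(C)Oc1cc2cc(c1O)Oc1ccc(cc1)CCc1cccc(O)c1Oc1cccc(c1)C[C@@H]2O[Si](C)(C)C(C)(C)C
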